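## Retrosynthetic overview

- Target 18 is the (2R,3S,4S) flavan-3,4-diol (2,3-trans, 3,4-cis). All protecting groups (three TBS, one SEM) are removed by fluoride in the last step, so the solvolysis-prone C4 carbinol never meets acid.
- Key disconnection (step 10): O1–C8a and C8–prenyl are cut together. The precursor is the open-chain anti,anti 1,3-diaryl-triol derivative 12, with a fluorine where O1 will sit. Rings A and B are bought; ring C (the pyran) is the only ring made.
- Enabling feature: on ring A the atoms C4a (side chain), C8a (O1), C8 (prenyl) and C7 (oxygen) are contiguous. An aryne across C8–C8a therefore lies between the tethered C2 alkoxide and the C7 oxygen, which directs its generation and polarises it. The alkoxide takes C8a; the carbanion left at C8 takes the prenyl group.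
- Stereotriad of 12: C2 by catalytic asymmetric alkynylation of ring B aldehyde 5 with ring A alkyne 4; C3 and C4 together by osmylation of the derived Z allylic silyl ether, anti to the allylic oxygen.
- Ring A alkyne 4: from 2,6-difluoro-4-hydroxybenzaldehyde by SEM protection, SNAr with methoxide (one fluorine kept as the aryne leaving group) and Ohira–Bestmann homologation.

Key step: step 10

Assumption: in step 4 the (S,S) antipode of ProPhenol is taken to deliver the alkynyl group to the Si face of 5, giving the (R)-carbinol (CIP order OH > arylethynyl > aryl > H); if the first run shows the opposite sense, the (R,R) ligand is used and nothing else changes.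

Assumption: 1 and 5 are taken as catalogue compounds.

## Route

Step 1
Reactants: 1 2,6-difluoro-4-hydroxybenzaldehyde
Product: 2 2,6-difluoro-4-{[2-(trimethylsilyl)ethoxy]methoxy}benzaldehyde
Conditions: SEMCl (1.2 equiv), K2CO3 (2 equiv), DMF, 0 °C to rt
Reagents that add atoms: 2-(trimethylsilyl)ethoxymethyl chloride (SEMCl), C[Si](C)(C)CCOCCl
Why: Williamson-type O-alkylation of an acidic phenol; the SEM acetal is chosen because it later directs ortho-lithiation and is removed by fluoride without acid.

Step 2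
Reactants: 2 2,6-difluoro-4-{[2-(trimethylsilyl)ethoxy]methoxy}benzaldehyde
Product: 3 2-fluoro-6-methoxy-4-{[2-(trimethylsilyl)ethoxy]methoxy}benzaldehyde
Conditions: NaOMe (1.05 equiv), MeOH/THF, 0 °C to rt
Reagents that add atoms: sodium methoxide, C[O-].[Na+]
Why: Nucleophilic aromatic substitution (SNAr) at one of the two equivalent C–F bonds ortho to the formyl group; the first methoxy group deactivates the ring, so substitution should stop with one fluorine left.

Step 3
Reactants: 3 2-fluoro-6-methoxy-4-{[2-(trimethylsilyl)ethoxy]methoxy}benzaldehyde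
Product: 4 2-ethynyl-1-fluoro-3-methoxy-5-{[2-(trimethylsilyl)ethoxy]methoxy}benzene
Conditions: dimethyl (1-diazo-2-oxopropyl)phosphonate (1.3 equiv), K2CO3 (2 equiv), MeOH, 0 °C to rt
Reagents that add atoms: dimethyl (1-diazo-2-oxopropyl)phosphonate, CC(=O)C(=[N+]=[N-])P(=O)(OC)OC
Why: Seyferth–Gilbert homologation in the Ohira–Bestmann variant converts the aryl aldehyde into the terminal alkyne under conditions mild enough for the SEM ether and the aryl fluoride.

Step 4
Reactants: 4 2-ethynyl-1-fluoro-3-methoxy-5-{[2-(trimethylsilyl)ethoxy]methoxy}benzene; 5 4-[(tert-butyldimethylsilyl)oxy]benzaldehyde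
Product: 7 (1R)-1-{4-[(tert-butyldimethylsilyl)oxy]phenyl}-3-(2-fluoro-6-methoxy-4-{[2-(trimethylsilyl)ethoxy]methoxy}phenyl)prop-2-yn-1-ol, via methylzinc acetylide 6 (not isolated)
Conditions: 4 (1.5 equiv), Me2Zn (3 equiv), (S,S)-ProPhenol (10 mol %), Ph3P=O (20 mol %), toluene, rt; then 5 (1.0 equiv), 4 °C; aqueous NH4Cl
Reagents that add atoms: none
Why: Catalytic enantioselective addition of an alkynylzinc to an aryl aldehyde with a dinuclear zinc–ProPhenol catalyst, an established reaction class for aryl aldehydes and arylacetylenes; the chiral dizinc pocket selects the Si face of 5 and sets the carbinol centre (the later C2) as R.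

Step 5
Reactants: 7 (1R)-1-{4-[(tert-butyldimethylsilyl)oxy]phenyl}-3-(2-fluoro-6-methoxy-4-{[2-(trimethylsilyl)ethoxy]methoxy}phenyl)prop-2-yn-1-ol
Product: 8 (1R)-1-{4-[(tert-butyldimethylsilyl)oxy]phenyl}-3-(2-fluoro-6-methoxy-4-{[2-(trimethylsilyl)ethoxy]methoxy}phenyl)prop-2-yn-1-yl triethylsilyl ether
Conditions: TESCl (1.3 equiv), imidazole (2.5 equiv), CH2Cl2, 0 °C
Reagents that add atoms: chlorotriethylsilane, CC[Si](Cl)(CC)CC
Why: Silylation under non-acidic conditions avoids ionisation of the doubly activated propargylic benzylic C–O bond; the TES ether is the one group that step 9 removes selectively, and as an ether it supports the anti-selective osmylation of step 7.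

Step 6
Reactants: 8 (1R)-propargylic triethylsilyl ether
Product: 9 (1S,2Z)-1-{4-[(tert-butyldimethylsilyl)oxy]phenyl}-3-(2-fluoro-6-methoxy-4-{[2-(trimethylsilyl)ethoxy]methoxy}phenyl)prop-2-en-1-yl triethylsilyl ether
Conditions: H2 (1 atm), Pd/CaCO3 poisoned with Pb(OAc)2 (Lindlar catalyst), quinoline, EtOAc/hexane, rt, stopped after one equivalent of H2
Reagents that add atoms: none
Why: Lindlar semi-hydrogenation delivers H2 syn on the poisoned palladium surface to give the Z alkene; the carbinol centre is untouched (the descriptor changes from R to S only because the CIP order changes).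

Step 7
Reactants: 9 (1S,2Z)-allylic triethylsilyl ether
Product: 10 (1S,2S,3R)-3-{4-[(tert-butyldimethylsilyl)oxy]phenyl}-1-(2-fluoro-6-methoxy-4-{[2-(trimethylsilyl)ethoxy]methoxy}phenyl)-3-[(triethylsilyl)oxy]propane-1,2-diol (anti,anti triad)
Conditions: OsO4 (5 mol %), NMO (2 equiv), acetone/H2O (8:1), 0 °C to rt; aqueous Na2SO3
Reagents that add atoms: N-methylmorpholine N-oxide, C[N+]1([O-])CCOCC1; water, O (OsO4, O=[Os](=O)(=O)=O, is the catalytic oxygen carrier)
Why: Substrate-controlled catalytic osmylation: in the conformer that puts the allylic C–H in the alkene plane (allylic 1,3-strain of the Z alkene), OsO4 should add anti to the silyloxy group (the empirical rule for allylic ethers, most reliable for Z alkenes), and syn addition to the Z alkene makes the two new carbinols erythro, so the future C3 and C4 are both set anti,anti relative to C2.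

Step 8
Reactants: 10 (1S,2S,3R)-diol
Product: 11 (1R,2R,3S)-2,3-bis[(tert-butyldimethylsilyl)oxy]-1-{4-[(tert-butyldimethylsilyl)oxy]phenyl}-3-(2-fluoro-6-methoxy-4-{[2-(trimethylsilyl)ethoxy]methoxy}phenyl)-1-[(triethylsilyl)oxy]propane
Conditions: TBSOTf (3 equiv), 2,6-lutidine (5 equiv), CH2Cl2, −78 to 0 °C
Reagents that add atoms: tert-butyldimethylsilyl trifluoromethanesulfonate, CC(C)(C)[Si](C)(C)OS(=O)(=O)C(F)(F)F
Why: Silyl triflate with a hindered pyridine base silylates the crowded vicinal diol at low temperature, where the SEM acetal should survive; TBS ethers are inert to butyllithium at low temperature and fall to fluoride at the end.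

Step 9
Reactants: 11 (1R,2R,3S)-tris-silyl ether
Product: 12 (1R,2R,3S)-2,3-bis[(tert-butyldimethylsilyl)oxy]-1-{4-[(tert-butyldimethylsilyl)oxy]phenyl}-3-(2-fluoro-6-methoxy-4-{[2-(trimethylsilyl)ethoxy]methoxy}phenyl)propan-1-ol
Conditions: PPTS (0.2 equiv), MeOH/CH2Cl2 (1:1), 0 °C
Reagents that add atoms: none
Why: Chemoselective acid-catalysed methanolysis of the triethylsilyl ether, which is far more acid-labile than secondary alkyl and aryl TBS ethers, frees only the hydroxyl that becomes O1; the Si–O bond is cleaved, so the carbinol configuration is kept.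

Step 10
Reactants: 12 (1R,2R,3S)-2,3-bis[(tert-butyldimethylsilyl)oxy]-1-{4-[(tert-butyldimethylsilyl)oxy]phenyl}-3-(2-fluoro-6-methoxy-4-{[2-(trimethylsilyl)ethoxy]methoxy}phenyl)propan-1-ol
Product: 16 (2R,3R,4S)-3,4-bis[(tert-butyldimethylsilyl)oxy]-2-{4-[(tert-butyldimethylsilyl)oxy]phenyl}-5-methoxy-8-(3-methylbut-2-en-1-yl)-7-{[2-(trimethylsilyl)ethoxy]methoxy}-3,4-dihydro-2H-chromene, via dilithio species 13 (not isolated), via aryne alkoxide 14 (not isolated), via 8-lithiochroman 15 (not isolated)
Conditions: n-BuLi (2.05 equiv), THF, −78 °C, 1 h; −78 to −10 °C over 1 h; then CuBr·SMe2 (10 mol %), prenyl bromide (1.5 equiv), −40 °C to rt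
Reagents that add atoms: 1-bromo-3-methylbut-2-ene (prenyl bromide), CC(C)=CCBr
Why: Proposed new method: n-BuLi first makes the lithium alkoxide and then lithiates the only ring A C–H flanked by fluorine and the SEM acetal oxygen (C8; such sites are metalated at −78 °C, whereas the C6–H between two alkoxy groups needs far higher temperature), and on warming the ortho-fluoroaryllithium loses LiF to give the C8–C8a aryne. The side-chain alkoxide, three carbons from the ring, can reach only C8a and closes the pyran ring by a 6-exo-dig attack that forms the O1–C8a bond; the C7 oxygen polarises the aryne towards the same carbon, because attack there leaves the carbanion at C8 next to the inductively stabilising, chelating SEM-oxy group. The resulting 8-lithiochroman is then allylated at the primary carbon of prenyl bromide through a catalytic arylcuprate (monovalent copper), so one flask forms the heterocycle, installs the C8 prenyl group and removes the fluorine. The closest known reaction types are the benzyne cyclisation of tethered heteroatom nucleophiles and the addition of a metalated nucleophile to a 3-alkoxyaryne made from a 3-alkoxyfluoroarene, followed by electrophilic capture of the aryl anion; the new element is a chiral secondary alkoxide as internal nucleophile combined with C-allylation of the relay anion. No stereocentre is formed or broken: the C2–O bond is retained, so the anti,anti triad of 12 maps directly onto the 2,3-trans-3,4-cis flavan. The selectivities needed are the site of metalation (secured by the F/O-acetal flanking), the direction of LiF loss (only one fluorine), the regiochemistry of O-arylation (tether length and aryne polarisation agree) and alpha over gamma allylation (hindered gamma carbon, and aryllithium in excess over copper favouring the diarylcuprate).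

Step 11
Reactants: 16 (2R,3R,4S)-protected 8-prenylflavan
Product: 18 (2R,3S,4S)-2-(4-hydroxyphenyl)-5-methoxy-8-(3-methylbut-2-en-1-yl)-3,4-dihydro-2H-chromene-3,4,7-triol, via SEM ether 17 (not isolated)
Conditions: TBAF (8 equiv), ethane-1,2-diamine (3 equiv), THF, 0 °C to rt; then DMPU, 45 °C; aqueous NH4Cl
Reagents that add atoms: none
Why: Fluoride-induced global deprotection: the three Si–O bonds should cleave at room temperature, and on warming fluoride attacks the trimethylsilyl group of the SEM acetal, which fragments to ethene, formaldehyde (trapped by the diamine) and the phenoxide, so no acid touches the C4 benzylic alcohol or the prenyl/phenol pair.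

## Compound list

1 | 2,6-difluoro-4-hydroxybenzaldehyde | O=Cc1c(F)cc(O)cc1F | starting material
2 | 2,6-difluoro-4-{[2-(trimethylsilyl)ethoxy]methoxy}benzaldehyde | O=Cc1c(F)cc(OCOCC[Si](C)(C)C)cc1F | intermediate
3 | 2-fluoro-6-methoxy-4-{[2-(trimethylsilyl)ethoxy]methoxy}benzaldehyde | COc1cc(OCOCC[Si](C)(C)C)cc(F)c1C=O | intermediate
4 | 2-ethynyl-1-fluoro-3-methoxy-5-{[2-(trimethylsilyl)ethoxy]methoxy}benzene | COc1cc(OCOCC[Si](C)(C)C)cc(F)c1C#C | intermediate
5 | 4-[(tert-butyldimethylsilyl)oxy]benzaldehyde | O=Cc1ccc(O[Si](C)(C)C(C)(C)C)cc1 | starting material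
6 | methylzinc acetylide of 4 | COc1cc(OCOCC[Si](C)(C)C)cc(F)c1C#C[Zn]C | intermediate (not isolated)
7 | (1R)-1-{4-[(tert-butyldimethylsilyl)oxy]phenyl}-3-(2-fluoro-6-methoxy-4-{[2-(trimethylsilyl)ethoxy]methoxy}phenyl)prop-2-yn-1-ol | COc1cc(OCOCC[Si](C)(C)C)cc(F)c1C#C[C@@H](c1ccc(O[Si](C)(C)C(C)(C)C)cc1)O | intermediate
8 | (1R)-triethylsilyl ether of 7 | COc1cc(OCOCC[Si](C)(C)C)cc(F)c1C#C[C@@H](c1ccc(O[Si](C)(C)C(C)(C)C)cc1)O[Si](CC)(CC)CC | intermediate
9 | (1S,2Z)-1-{4-[(tert-butyldimethylsilyl)oxy]phenyl}-3-(2-fluoro-6-methoxy-4-{[2-(trimethylsilyl)ethoxy]methoxy}phenyl)prop-2-en-1-yl triethylsilyl ether | COc1cc(OCOCC[Si](C)(C)C)cc(F)c1/C=C\[C@@H](c1ccc(O[Si](C)(C)C(C)(C)C)cc1)O[Si](CC)(CC)CC | intermediate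
10 | (1S,2S,3R)-3-{4-[(tert-butyldimethylsilyl)oxy]phenyl}-1-(2-fluoro-6-methoxy-4-{[2-(trimethylsilyl)ethoxy]methoxy}phenyl)-3-[(triethylsilyl)oxy]propane-1,2-diol | COc1cc(OCOCC[Si](C)(C)C)cc(F)c1[C@H](O)[C@H](O)[C@@H](c1ccc(O[Si](C)(C)C(C)(C)C)cc1)O[Si](CC)(CC)CC | intermediate
11 | (1R,2R,3S)-2,3-bis[(tert-butyldimethylsilyl)oxy]-1-{4-[(tert-butyldimethylsilyl)oxy]phenyl}-3-(2-fluoro-6-methoxy-4-{[2-(trimethylsilyl)ethoxy]methoxy}phenyl)-1-[(triethylsilyl)oxy]propane | COc1cc(OCOCC[Si](C)(C)C)cc(F)c1[C@H](O[Si](C)(C)C(C)(C)C)[C@H](O[Si](C)(C)C(C)(C)C)[C@@H](c1ccc(O[Si](C)(C)C(C)(C)C)cc1)O[Si](CC)(CC)CC | intermediate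
12 | (1R,2R,3S)-2,3-bis[(tert-butyldimethylsilyl)oxy]-1-{4-[(tert-butyldimethylsilyl)oxy]phenyl}-3-(2-fluoro-6-methoxy-4-{[2-(trimethylsilyl)ethoxy]methoxy}phenyl)propan-1-ol | COc1cc(OCOCC[Si](C)(C)C)cc(F)c1[C@H](O[Si](C)(C)C(C)(C)C)[C@H](O[Si](C)(C)C(C)(C)C)[C@@H](c1ccc(O[Si](C)(C)C(C)(C)C)cc1)O | intermediate
13 | lithium alkoxide of 12 lithiated at the ring A carbon between F and the SEM-oxy group | COc1cc(OCOCC[Si](C)(C)C)c([Li])c(F)c1[C@H](O[Si](C)(C)C(C)(C)C)[C@H](O[Si](C)(C)C(C)(C)C)[C@@H](c1ccc(O[Si](C)(C)C(C)(C)C)cc1)O[Li] | intermediate (not isolated)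
14 | aryne (C8–C8a) bearing the lithium alkoxide side chain | COC1=C([C@H](O[Si](C)(C)C(C)(C)C)[C@H](O[Si](C)(C)C(C)(C)C)[C@@H](c2ccc(O[Si](C)(C)C(C)(C)C)cc2)O[Li])C#CC(OCOCC[Si](C)(C)C)=C1 | intermediate (not isolated)
15 | 8-lithio derivative of the protected flavan | COc1cc(OCOCC[Si](C)(C)C)c([Li])c2c1[C@H](O[Si](C)(C)C(C)(C)C)[C@H](O[Si](C)(C)C(C)(C)C)[C@@H](c1ccc(O[Si](C)(C)C(C)(C)C)cc1)O2 | intermediate (not isolated)
16 | (2R,3R,4S)-3,4-bis[(tert-butyldimethylsilyl)oxy]-2-{4-[(tert-butyldimethylsilyl)oxy]phenyl}-5-methoxy-8-(3-methylbut-2-en-1-yl)-7-{[2-(trimethylsilyl)ethoxy]methoxy}-3,4-dihydro-2H-chromene | COc1cc(OCOCC[Si](C)(C)C)c(CC=C(C)C)c2c1[C@H](O[Si](C)(C)C(C)(C)C)[C@H](O[Si](C)(C)C(C)(C)C)[C@@H](c1ccc(O[Si](C)(C)C(C)(C)C)cc1)O2 | intermediate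
17 | (2R,3S,4S)-2-(4-hydroxyphenyl)-5-methoxy-8-(3-methylbut-2-en-1-yl)-7-{[2-(trimethylsilyl)ethoxy]methoxy}-3,4-dihydro-2H-chromene-3,4-diol | COc1cc(OCOCC[Si](C)(C)C)c(CC=C(C)C)c2c1[C@H](O)[C@H](O)[C@@H](c1ccc(O)cc1)O2 | intermediate (not isolated)
18 | (2R,3S,4S)-2-(4-hydroxyphenyl)-5-methoxy-8-(3-methylbut-2-en-1-yl)-3,4-dihydro-2H-chromene-3,4,7-triol (5-O-methyl-8-prenylafzelechin-4beta-ol) | COc1cc(O)c(CC=C(C)C)c2c1[C@H](O)[C@H](O)[C@@H](c1ccc(O)cc1)O2 | target

## Step count and risks

Total step count: 11. Longest linear sequence: 11 steps (1 to 18); aldehyde 5 is bought and enters in step 4.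

Steps most likely to fail, riskiest first:

**Step 10 (proposed new method).** The relay may break down: the 8-lithio intermediate may be protonated, or may couple unselectively with the allylic bromide, before clean capture, so that ring closure and prenylation do not both succeed in one flask. The fallback uses known chemistry, sets out from 12 and returns at 16. Alcohol 12 is cyclised by the classical benzyne cyclisation with a proton quench (n-BuLi, 2 equiv, THF, −78 to −10 °C, then NH4Cl) to the 8-unsubstituted protected flavan F1. Electrophilic bromination with NBS in CH2Cl2 at the ring A position next to O1, the usual site for 5,7-dialkoxyflavans, gives the 8-bromide F2. Bromine–lithium exchange with t-BuLi at −78 °C, then CuBr·SMe2 (10 mol %) and prenyl bromide, gives 16.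

**Step 7.** Facial selectivity may be poor, or the osmylation slow, at the hindered open-chain Z alkene, where an aryl group sits on the carbinol carbon. The fallback moves the dihydroxylation onto the ring, sets out from 7 and returns at 16. Lindlar semi-hydrogenation of the free alcohol 7 gives the (S,Z)-allylic alcohol F3. Benzyne cyclisation of its lithium alkoxide (n-BuLi, 2 equiv, THF, −78 to −10 °C, NH4Cl quench), which the Z alkene holds next to the fluorine-bearing carbon, gives the (S)-flav-3-ene F4. OsO4/NMO then adds anti to the C2 aryl group, the established way to 2,3-trans-3,4-cis flavan-3,4-diols, to give the diol F5. TBSOTf/2,6-lutidine converts F5 into the protected flavan F1, which goes through the bromide F2 to 16 as described for step 10. This order also removes any silyl ether next to the alkoxide during ring closure, and so any base-induced silyl migration.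

**Step 11.** Cleavage of the aryl SEM acetal may be incomplete at a temperature the unprotected flavan-3,4-diol tolerates, or the free product may epimerise or decompose under warm, basic fluoride. The fallback separates the two events, sets out from 16 and returns at 18. The SEM group is removed first, while O3 and O4 are still silylated, with MgBr2·OEt2 in Et2O/MeNO2 at rt (chelation-assisted acetal cleavage that leaves TBS ethers), giving the 7-phenol F6. The three TBS groups are then removed at 0 °C with TBAF buffered with AcOH, giving 18.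

## Further compounds

F1 | step 10 | (2R,3R,4S)-3,4-bis[(tert-butyldimethylsilyl)oxy]-2-{4-[(tert-butyldimethylsilyl)oxy]phenyl}-5-methoxy-7-{[2-(trimethylsilyl)ethoxy]methoxy}-3,4-dihydro-2H-chromene | COc1cc(OCOCC[Si](C)(C)C)cc2c1[C@H](O[Si](C)(C)C(C)(C)C)[C@H](O[Si](C)(C)C(C)(C)C)[C@@H](c1ccc(O[Si](C)(C)C(C)(C)C)cc1)O2
F2 | step 10 | (2R,3R,4S)-8-bromo-3,4-bis[(tert-butyldimethylsilyl)oxy]-2-{4-[(tert-butyldimethylsilyl)oxy]phenyl}-5-methoxy-7-{[2-(trimethylsilyl)ethoxy]methoxy}-3,4-dihydro-2H-chromene | COc1cc(OCOCC[Si](C)(C)C)c(Br)c2c1[C@H](O[Si](C)(C)C(C)(C)C)[C@H](O[Si](C)(C)C(C)(C)C)[C@@H](c1ccc(O[Si](C)(C)C(C)(C)C)cc1)O2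
F3 | step 7 | (1S,2Z)-1-{4-[(tert-butyldimethylsilyl)oxy]phenyl}-3-(2-fluoro-6-methoxy-4-{[2-(trimethylsilyl)ethoxy]methoxy}phenyl)prop-2-en-1-ol | COc1cc(OCOCC[Si](C)(C)C)cc(F)c1/C=C\[C@@H](c1ccc(O[Si](C)(C)C(C)(C)C)cc1)O
F4 | step 7 | (2S)-2-{4-[(tert-butyldimethylsilyl)oxy]phenyl}-5-methoxy-7-{[2-(trimethylsilyl)ethoxy]methoxy}-2H-chromene | COc1cc(OCOCC[Si](C)(C)C)cc2c1C=C[C@@H](c1ccc(O[Si](C)(C)C(C)(C)C)cc1)O2
F5 | step 7 | (2R,3S,4S)-2-{4-[(tert-butyldimethylsilyl)oxy]phenyl}-5-methoxy-7-{[2-(trimethylsilyl)ethoxy]methoxy}-3,4-dihydro-2H-chromene-3,4-diol | COc1cc(OCOCC[Si](C)(C)C)cc2c1[C@H](O)[C@H](O)[C@@H](c1ccc(O[Si](C)(C)C(C)(C)C)cc1)O2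
F6 | step 11 | (2R,3R,4S)-3,4-bis[(tert-butyldimethylsilyl)oxy]-2-{4-[(tert-butyldimethylsilyl)oxy]phenyl}-5-methoxy-8-(3-methylbut-2-en-1-yl)-3,4-dihydro-2H-chromen-7-ol | COc1cc(O)c(CC=C(C)C)c2c1[C@H](O[Si](C)(C)C(C)(C)C)[C@H](O[Si](C)(C)C(C)(C)C)[C@@H](c1ccc(O[Si](C)(C)C(C)(C)C)cc1)O2
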